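The benzene ring (C1 CO2Me, C2 OH, C4 OMe, C6 icosyl) is treated as the dehydrogenated form of a 6-alkyl-2,4-dioxocyclohexanecarboxylate. The 1,3-related oxygens on C2 and C4 and the ester on C1 come from a malonate and a methyl ketone, and C6, which carries the icosyl chain, was the β-carbon of an enone. A single Michael–Claisen annulation of dimethyl malonate 4 onto (E)-tetracos-3-en-2-one 3 forges C1–C6 and C2–C3 and closes the six-membered ring. The precursor is a plain linear C24 methyl enone, available in one cross-metathesis from docos-1-ene 1. Bromine-mediated aromatization and methylation of the free, non-hydrogen-bonded C4 hydroxyl finish the synthesis.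

Key step: step 2

Remark on the chemistry: the target has no stereocentre. C1 and C6 of compounds 5 to 8 form without control (racemic, 8 also as diastereomers), are drawn without descriptors and vanish on aromatization. Compound 7 is drawn as one enol tautomer of the 2,4-dione.

Step 1
Reactants: 1 docos-1-ene; 2 but-3-en-2-one (methyl vinyl ketone)
Product: 3 (E)-tetracos-3-en-2-one
Conditions: 2 (3 equiv), second-generation Grubbs catalyst (H2IMes)(PCy3)Cl2Ru=CHPh (2 mol%), CH2Cl2, 40 °C
Reagents that add atoms: none
Why: Ruthenium-carbene olefin cross-metathesis between a terminal alkene that homodimerizes reversibly and an electron-poor enone that does not homodimerize should, with excess 2 and loss of ethene, funnel the material to the conjugated cross product, which equilibrates to the E isomer.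

Step 2
Reactants: 3 (E)-tetracos-3-en-2-one; 4 dimethyl malonate
Product: 7 methyl 2-hydroxy-6-icosyl-4-oxocyclohex-2-ene-1-carboxylate (racemic), via Michael adduct 5 (not isolated), via sodium enolate 6 (not isolated)
Conditions: 4 (1.2 equiv), NaOMe (1.2 equiv), MeOH/THF, 65 °C; then 1 M aq HCl, 0 °C
Reagents that add atoms: none
Why: This is a Michael–Claisen annulation, the established entry to 6-alkyl-dihydroresorcylate esters: the sodium enolate of 4 adds in conjugate fashion to C4 of enone 3 (ring bond C1–C6) and proton transfer gives adduct 5. Reversible deprotonation of the terminal acetyl methyl then provides the enolate that attacks one of the two equivalent ester carbonyls (ring bond C2–C3) and expels methoxide. The ring closes in the 6-(enolendo)-exo-trig mode, the only productive one, because the alternative ketone enolate at the internal CH2 could only form a four-membered ring. The sp3 centres C1 and C6 arise without control as a racemic, C1-epimerizable mixture, which is immaterial since both become sp2 in step 3. The required 1,4- over 1,2-selectivity follows from the soft, stabilized malonate anion, whose carbonyl addition is reversible, and methoxide in methanol cannot scramble the methyl esters. The sequence is pulled forward by irreversible deprotonation of the acidic cyclic 1,3-dione to enolate 6, which cold aqueous HCl should convert into 7 without hydrolysis or decarboxylation.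

Step 3
Reactants: 7 methyl 2-hydroxy-6-icosyl-4-oxocyclohex-2-ene-1-carboxylate
Product: 9 methyl 2,4-dihydroxy-6-icosylbenzoate, via bromo dione 8 (not isolated)
Conditions: Br2 (1.05 equiv), DMF, 20 °C, then 80 °C
Reagents that add atoms: none
Why: Halogenation–dehydrohalogenation aromatization, established for 6-alkyl-2,4-dioxocyclohexanecarboxylates: the enolized 1,3-dione is brominated at C3 to give 8, whose dienol tautomer should lose HBr by 1,4-elimination (H from C6, bromide from C3) on warming in HBr-buffering DMF and then tautomerize to the resorcylate, while one equivalent of Br2 and a ceiling of 80 °C should spare the ring positions and the ester.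

Step 4
Reactants: 9 methyl 2,4-dihydroxy-6-icosylbenzoate
Product: 10 methyl 2-hydroxy-6-icosyl-4-methoxybenzoate
Conditions: MeI (1.05 equiv), K2CO3 (1.2 equiv), acetone, 56 °C
Reagents that add atoms: iodomethane (MeI), CI
Why: Williamson O-methylation in which the C4 hydroxyl, para to the ester and outside the intramolecular hydrogen bond that ties the C2 hydroxyl to the ester carbonyl, is the more acidic and more nucleophilic site, so one equivalent of MeI under mild carbonate conditions should alkylate it selectively, as is routine for orsellinate-type esters.

Compound list
1 | docos-1-ene | CCCCCCCCCCCCCCCCCCCCC=C | starting material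
2 | but-3-en-2-one (methyl vinyl ketone) | C=CC(C)=O | starting material
3 | (E)-tetracos-3-en-2-one | CCCCCCCCCCCCCCCCCCCC/C=C/C(C)=O | intermediate
4 | dimethyl malonate (dimethyl propanedioate) | COC(=O)CC(=O)OC | starting material
5 | dimethyl 2-(2-oxotetracosan-4-yl)propanedioate (racemic Michael adduct, not isolated) | CCCCCCCCCCCCCCCCCCCCC(CC(C)=O)C(C(=O)OC)C(=O)OC | intermediate
6 | sodium 5-icosyl-6-(methoxycarbonyl)-3-oxocyclohex-1-en-1-olate (racemic, not isolated) | CCCCCCCCCCCCCCCCCCCCC1CC(=O)C=C([O-])C1C(=O)OC.[Na+] | intermediate
7 | methyl 2-hydroxy-6-icosyl-4-oxocyclohex-2-ene-1-carboxylate (racemic; enol form of methyl 6-icosyl-2,4-dioxocyclohexane-1-carboxylate) | CCCCCCCCCCCCCCCCCCCCC1CC(=O)C=C(O)C1C(=O)OC | intermediate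
8 | methyl 3-bromo-6-icosyl-2,4-dioxocyclohexane-1-carboxylate (stereoisomer mixture, not isolated) | CCCCCCCCCCCCCCCCCCCCC1CC(=O)C(Br)C(=O)C1C(=O)OC | intermediate
9 | methyl 2,4-dihydroxy-6-icosylbenzoate | CCCCCCCCCCCCCCCCCCCCc1cc(O)cc(O)c1C(=O)OC | intermediate
10 | methyl 2-hydroxy-6-icosyl-4-methoxybenzoate (CNP0075630.0) | CCCCCCCCCCCCCCCCCCCCc1cc(OC)cc(O)c1C(=O)OC | target

Total step count: 4. Longest linear sequence: 4 steps (1 → 3 → 7 → 9 → 10).

Steps most likely to fail

Step 2. The waxy, enolizable enone may self-condense under methoxide or stay poorly solvated, so that conjugate addition and ring closure remain incomplete. Adventitious water could also hydrolyse and decarboxylate the β-keto ester. The fallback sets out from 1 and removes the enolizable acceptor by exchanging the roles of the two partners. Cross-metathesis of 1 with methyl acrylate (C=CC(=O)OC; second-generation Grubbs catalyst (H2IMes)(PCy3)Cl2Ru=CHPh, CH2Cl2, 40 °C) should give methyl (E)-tricos-2-enoate F1. The sodium enolate of methyl acetoacetate (CC(=O)CC(=O)OC; NaOMe, MeOH/THF, 65 °C) should then add to the β-carbon of F1 to give dimethyl 2-acetyl-3-icosylpentanedioate F2, which is not isolated. Its acetyl methyl enolate closes onto the distal ester in a Claisen condensation, forming C1–C6 and C3–C4 instead, and gives sodium enolate 6. Cold aqueous HCl then returns the route at 7.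

Step 3. Electrophilic bromination of the electron-rich ring as soon as it forms may compete with dehydrobromination, and HBr at elevated temperature may cleave the ester and trigger decarboxylation. The fallback sets out from 7 and drives the halogenation to a single defined end point. Excess Br2 (3.1 equiv, AcOH, 20 to 50 °C) should aromatize and brominate both free ring positions to give methyl 3,5-dibromo-2,4-dihydroxy-6-icosylbenzoate F3. Hydrogenolysis of both C–Br bonds (H2 1 atm, Pd/C, NaOAc, EtOAc/MeOH, 20 °C) should then return the route at 9.

Step 1. Homodimerization of the terminal alkene, and double-bond migration by ruthenium hydride species before metathesis, would give chain-shortened homologues that are hard to remove from a long-chain enone. The fallback sets out from 1 and fixes the chain length by oxidative cleavage. Ozonolysis (O3, CH2Cl2, −40 °C; then PPh3) should give henicosanal F4. A Wittig reaction with the stabilized ylide 1-(triphenylphosphoranylidene)propan-2-one (CC(=O)C=P(c1ccccc1)(c1ccccc1)c1ccccc1; toluene, 80 °C) should then deliver the E enone and return the route at 3.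

Further compounds
F1 | step 2 | methyl (E)-tricos-2-enoate | CCCCCCCCCCCCCCCCCCCC/C=C/C(=O)OC
F2 | step 2 | dimethyl 2-acetyl-3-icosylpentanedioate (stereoisomer mixture, not isolated) | CCCCCCCCCCCCCCCCCCCCC(CC(=O)OC)C(C(C)=O)C(=O)OC
F3 | step 3 | methyl 3,5-dibromo-2,4-dihydroxy-6-icosylbenzoate | CCCCCCCCCCCCCCCCCCCCc1c(Br)c(O)c(Br)c(O)c1C(=O)OC
F4 | step 1 | henicosanal | CCCCCCCCCCCCCCCCCCCCC=O
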